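## The problem

Compound 17 is a 2,3-trans-dihydroflavonol 3-methyl ether: a chroman-4-one (ring A fused to the pyranone ring C; flavonoid numbering O1, C2, C3, C4, C4a–C8a, ring B primed) with methoxy groups at C3, C5 and C7 and a 2,5-dihydroxy-4-methoxyphenyl ring B at C2. It has two adjacent stereocentres, C2 (R) and C3 (R). Their trans, diequatorial relationship is the thermodynamically preferred one, so C3 can be set relative to C2, whereas C2 has to be set absolutely. C3 is α to the ketone and the C2–O1 bond is β to it, so base can enolise the ketone and expel the ring A phenoxide, which would destroy both centres; dehydrogenation to the flavonol is a second drain. Ring B is a hydroquinone that air oxidises to the quinone, so its two hydroxyl groups must stay masked until the last step and be released under neutral conditions that spare the 5-methoxy group peri to the carbonyl. Because the molecule has four methyl ethers and two free phenols, the C3 methyl ether must be introduced at a stage where no other hydroxyl group is free. Ring A is phloroglucinol-derived, so any intermediate with a leaving group at the benzylic C4 ionises readily under acid. The enabling feature is that C3 (ether) and C4 (ketone) are adjacent oxidised carbons of ring C, the oxidation pattern of a C3=C4 alkene in a 2-aryl-2H-chromene whose only stereocentre is the allylic, benzylic C2; that alkene can be made by ring-closing metathesis, and the C2 aryl group can then direct the oxygenation of C3.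

## Retrosynthesis

**17 to 16.** The two phenolic O–H bonds of ring B are traced back to benzyl ethers in 16. Benzyl is preferred to methyl (not distinguishable from the four methyl ethers) and to acetal or silyl groups (acid or organolithium steps lie on the route). The precursor no longer contains the air-sensitive hydroquinone. The forward hydrogenolysis must spare the cyclic benzylic C2–O1 ether and the aryl ketone.

**16 to 15.** The C3 O–CH3 bond is cut, giving α-ketol 15. Methylating here, and not at the diol stage, means only one hydroxyl group is free. The forward step must alkylate without enolising the ketone.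

**15 to 14.** The C4 carbonyl is traced back to the benzylic alcohol of cis-diol 14. This turns the carbonyl into a problem of alkene oxygenation. The forward oxidation must take the ring-A-activated benzylic carbinol, leave the C3 carbinol alone and not break the C3–C4 bond; for that reason a hydride-abstracting quinone is chosen over activated MnO2, which tends to cleave cis-1,2-diols.

**14 to 13.** Both C–O bonds at C3 and C4 are cut, leading to 2H-chromene 13. Epoxidation would give an acid-labile benzylic epoxide needing a separate opening, and hydroboration would leave C4 as a methylene group. The precursor has one stereocentre instead of three. The forward dihydroxylation must occur on the face opposite the C2 aryl group; the C4 configuration is irrelevant because it is erased in the next step.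

**13 to 12.** The C3=C4 bond is cut by ring-closing metathesis, giving diene 12. The neighbouring cuts are weaker: O1–C2 by oxa-Michael closure of a chalcone is reversible and hard to control, and C4–C4a by acylation needs strong acid next to an ionisable ether. The metathesis cut places the single stereocentre in an acyclic ether flanked by two plain vinyl groups. The forward reaction needs no stereocontrol but must not migrate the allylic double bond or ionise C2–O.

**12 to 2 and 10.** The O1–C2 bond is cut to phenol 2 (used as its lithium phenoxide 11) and linear cinnamyl carbonate 10. Displacement at a preformed secondary benzylic alcohol would run through an ionisation-prone centre, whereas iridium-catalysed allylic etherification creates the centre from achiral partners. Both fragments are achiral and of similar size. The forward step must be branched-selective and enantioselective.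

**10 to 6 and 7.** The carbonate C–O bond, the oxidation level of the allylic carbon and the C=C bond are unravelled through alcohol 9 and ester 8 to aldehyde 6 and phosphonate 7. This is the standard way to an (E)-cinnamyl electrophile; the forward steps only need (E)-selectivity and non-acidic work-ups.

**6 to 3.** The aryl–CHO bond is cut to diether 4 (forward through iminium salt 5), and the two O–benzyl bonds to 2-methoxyhydroquinone 3. The forward formylation must go para to the methoxy group, the only unhindered position activated by two donors.

**2 to 1.** The vinyl C=C bond is cut to the commercial salicylaldehyde 1 by Wittig methylenation, which already carries the complete ring A oxygenation.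

## Roads not taken

Alternative 1: The cut is through C2–C3 and the C3–O bond of an open chain, with ring C closed afterwards at O1–C8a. In the forward step Rh2(OAc)4 decomposes diazoketone A2 in the presence of methanol, and the O–H insertion is interrupted at the ylide stage by aldol addition to aldehyde 6 under a chiral phosphoric acid, giving A1; fluoride displacement in A1 would then lead to 16.
- Merits: it is convergent, uses aldehyde 6 as well, brings in the C3 methoxy group directly from methanol and forms both stereocentres in one step. In these respects it is shorter than the chosen plan and avoids methylating an α-ketol.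
- Weak points: aldehyde 6 is electron-rich and ortho-substituted, so the trapping has to outrun the simple proton shift to the O–H insertion product. The required erythro (2R,3R) isomer must come from catalyst control alone. The ring closure is a nucleophilic aromatic substitution on a fluoroarene that two methoxy groups deactivate, so it needs strong base on a β-hydroxy ketone, inviting retro-aldol cleavage and epimerisation.
- Comparison: the chosen plan sets against it two separately precedented stereo-defining steps and a ring closure under neutral conditions.

Alternative 2: The cut is through C3–C4 and O1–C2 in a [4+2] sense. Benzylic alcohol A4 loses water under a chiral BINOL phosphoric acid to give ortho-quinone methide A5, which adds to (E)-enol acetate A6 to give the 2,3-trans chromanyl acetate A3.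
- Merits: both ring C bonds and both stereocentres form at once from achiral partners, and the (E)-geometry translates into the trans relationship. In bond-forming economy this is better than the chosen plan.
- Weak points: the oxygen of A5 must bond to the aryl-bearing carbon of A6, so the styrene polarisation has to override the opposing enol-ester polarisation. A5 from a trioxygenated ring forms easily but also oligomerises. A3 still needs a methylene-to-carbonyl oxidation at C4 in the presence of two benzyl ethers and an activated C2–H, and an acetate-to-methyl ether exchange, before it reaches 16.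
- Comparison: the chosen plan delivers C4 at an oxidisable level through the alkene and needs no C–H oxidation.

Alternative 3: The cut is through O1–C8a and C4–C4a, with ring A added last as an aryne. CsF releases aryne A9 from silylaryl triflate A8, the benzylic alkoxide of hydroxy ester A10 adds to it and the aryl anion acylates itself on the ester, giving A7, which is identical with 16.
- Merits: it is the most convergent road, the regiochemistry of the aryne addition is the favourable one (attack meta to the flanking methoxy group), and it reaches 16 with C3–OMe, C4=O and both stereocentres in place. After the key step it is clearly shorter than the chosen plan and avoids both the diol oxidation and the α-ketol methylation.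
- Weak points: A10 must be made as the single erythro (2R,3R) isomer, which is not the syn-dihydroxylation product of cinnamate 8. A β-hydroxy-α-alkoxy ester under fluoride and alkoxide is open to retro-aldol cleavage and α-epimerisation. The hindered secondary alkoxide may add slowly, and protonation of the aryl anion before acylation would stop at the open aryl ether. A8 needs its own multistep preparation.
- Comparison: the chosen plan sets against it that its two stereocentres are made one at a time, first by catalyst and then by substrate control, and are never exposed together in an open, enolisable chain under base.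

Key step: step 8

Assumption: the sense of induction of the iridium–phosphoramidite catalyst is taken from unsubstituted cinnamyl carbonates, where the (Ra,Rc,Rc) ligand gives (R)-aryl ethers. The CIP ranking at C2 of 12 is the same (O > aryl > vinyl > H), so the (Sa,Sc,Sc) ligand L, O,O'-(1,1'-binaphthalene-2,2'-diyl) N,N-bis(1-phenylethyl)phosphoramidite, is specified for (S)-12; its mirror image would be used if the ortho-benzyloxy group reversed the sense.

## Steps

Step 1
Reactants: 1 2-hydroxy-4,6-dimethoxybenzaldehyde
Product: 2 2-ethenyl-3,5-dimethoxyphenol
Conditions: Ph3PCH3Br (2.5 equiv), KOtBu (2.5 equiv), THF, 0 °C to rt; aq. NH4Cl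
Reagents that add atoms: methyltriphenylphosphonium bromide, C[P+](c1ccccc1)(c1ccccc1)c1ccccc1.[Br-]
Why: Wittig methylenation; excess ylide first forms the phenoxide and then converts the formyl group into the vinyl group, as is standard for salicylaldehydes, and no stereocentre is involved.

Step 2
Reactants: 3 2-methoxyhydroquinone
Product: 4 1,4-bis(benzyloxy)-2-methoxybenzene
Conditions: BnBr (2.3 equiv), K2CO3, DMF, 60 °C, argon
Reagents that add atoms: benzyl bromide, BrCc1ccccc1
Why: Williamson etherification of both phenols; benzyl is chosen because it should survive POCl3, hydride, organolithium, ruthenium, osmium, DDQ and Ag2O and leaves at the end under neutral hydrogenolysis.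

Step 3
Reactants: 4 1,4-bis(benzyloxy)-2-methoxybenzene
Product: 6 2,5-bis(benzyloxy)-4-methoxybenzaldehyde, via iminium chloride 5 (not isolated)
Conditions: POCl3, DMF, 0 to 70 °C; then ice-water, aq. NaOAc
Reagents that add atoms: N,N-dimethylformamide, CN(C)C=O; water, O; phosphoryl chloride, O=P(Cl)(Cl)Cl (gives only the chloride counter-ion of 5)
Why: Vilsmeier–Haack formylation; the position para to the methoxy group and ortho to a benzyloxy group is the only unhindered one activated by two donors, as in the formylation of 1,2,4-trimethoxybenzene, so the 2,5-bis(benzyloxy)-4-methoxy pattern should result.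

Step 4
Reactants: 6 2,5-bis(benzyloxy)-4-methoxybenzaldehyde; 7 triethyl phosphonoacetate
Product: 8 ethyl (E)-3-[2,5-bis(benzyloxy)-4-methoxyphenyl]prop-2-enoate
Conditions: LiCl, DBU, MeCN, rt
Reagents that add atoms: none
Why: Horner–Wadsworth–Emmons olefination under mild LiCl/DBU activation should give the (E)-cinnamate, the geometry needed for the linear (E)-carbonate.

Step 5
Reactants: 8 ethyl (E)-3-[2,5-bis(benzyloxy)-4-methoxyphenyl]prop-2-enoate
Product: 9 (E)-3-[2,5-bis(benzyloxy)-4-methoxyphenyl]prop-2-en-1-ol
Conditions: i-Bu2AlH (2.3 equiv), CH2Cl2, −78 °C; aq. potassium sodium tartrate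
Reagents that add atoms: none
Why: 1,2-Reduction of the unsaturated ester by i-Bu2AlH at low temperature gives the allylic alcohol without touching the alkene, and the neutral tartrate work-up avoids ionisation of the electron-rich cinnamyl alcohol.

Step 6
Reactants: 9 (E)-3-[2,5-bis(benzyloxy)-4-methoxyphenyl]prop-2-en-1-ol
Product: 10 (E)-3-[2,5-bis(benzyloxy)-4-methoxyphenyl]prop-2-en-1-yl methyl carbonate
Conditions: ClCO2Me, pyridine, CH2Cl2, 0 °C
Reagents that add atoms: methyl chloroformate, COC(=O)Cl
Why: Acylation of the primary alcohol gives the carbonate leaving group used in iridium-catalysed allylic substitution; the product is filtered through base-washed silica only.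

Step 7
Reactants: 2 2-ethenyl-3,5-dimethoxyphenol; 10 (E)-3-[2,5-bis(benzyloxy)-4-methoxyphenyl]prop-2-en-1-yl methyl carbonate
Product: 12 (S)-1-[2,5-bis(benzyloxy)-4-methoxyphenyl]prop-2-en-1-yl 2-ethenyl-3,5-dimethoxyphenyl ether, via lithium phenoxide 11 (not isolated)
Conditions: 2, n-BuLi, THF, −78 to 0 °C; then 10, [Ir(cod)Cl]2 (2 mol %), (Sa,Sc,Sc)-L (4 mol %, preactivated with n-PrNH2), THF, 25 °C
Reagents that add atoms: n-butyllithium, CCCC[Li] (gives only the lithium of 11; no atom of it remains in 12)
Why: Iridium-catalysed asymmetric allylic etherification: the cyclometalated iridium–phosphoramidite complex ionises the linear carbonate to an allyl complex and the aryloxide attacks the aryl-substituted terminus to give the branched ether, a reaction established for aryloxides including ortho-vinyl ones. The C2 stereocentre is set by the chiral ligand (catalyst control).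

Step 8
Reactants: 12 (S)-1-[2,5-bis(benzyloxy)-4-methoxyphenyl]prop-2-en-1-yl 2-ethenyl-3,5-dimethoxyphenyl ether
Product: 13 (S)-2-[2,5-bis(benzyloxy)-4-methoxyphenyl]-5,7-dimethoxy-2H-chromene
Conditions: RuCl2(=CHPh)(H2IMes)(PCy3) (second-generation Grubbs catalyst, 5 mol %), 1,4-benzoquinone (10 mol %), CH2Cl2 (0.01 M), 40 °C, dark
Reagents that add atoms: none
Why: Olefin metathesis by [2+2] addition and cycloreversion: the ruthenium benzylidene exchanges first with the unhindered vinyl group of the allylic ether, the new alkylidene adds across the neighbouring styrene to a ruthenacyclobutane, and cycloreversion forms the C3=C4 bond and a ruthenium methylidene that carries the chain with loss of ethylene. The closest known reaction type is the ring-closing metathesis of 2-vinylaryl allyl ethers to 2H-chromenes, established also for 2-aryl cases made by iridium-catalysed etherification. Ring C closes as a six-membered ring by joining the two internal alkene carbons of the diene, the cis geometry of the new alkene being imposed by the ring; the arene holds the two chains ortho to each other, so cyclisation should outrun oligomerisation at high dilution. No stereocentre is formed, and C2 is not a reacting centre, so its configuration should pass unchanged into 13. The selectivity needed is against migration of the allylic double bond by ruthenium hydrides, which would lead to an enol ether and ring contraction; benzoquinone as hydride scavenger, moderate temperature and a short reaction time are meant to secure this. The second requirement, no ionisation of the doubly activated C2–O bond, is met by the neutral, acid-free medium. Escape of ethylene makes the closure irreversible.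

Step 9
Reactants: 13 (S)-2-[2,5-bis(benzyloxy)-4-methoxyphenyl]-5,7-dimethoxy-2H-chromene
Product: 14 (2R,3S,4S)-2-[2,5-bis(benzyloxy)-4-methoxyphenyl]-5,7-dimethoxychromane-3,4-diol (2,3-trans, 3,4-cis)
Conditions: K2OsO2(OH)4 (2 mol %), NMO (1.5 equiv), acetone/H2O (10:1), 0 °C to rt; aq. Na2SO3
Reagents that add atoms: N-methylmorpholine N-oxide, C[N+]1([O-])CCOCC1; water, O
Why: Upjohn dihydroxylation; OsO4 adds suprafacially to C3=C4 from the face opposite the C2 aryl group, as is general for 2-aryl-2H-chromenes, so the C3 oxygen is set trans to the aryl group (substrate control by C2). The cis C4 hydroxyl, whose configuration is erased later, comes with it.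

Step 10
Reactants: 14 (2R,3S,4S)-2-[2,5-bis(benzyloxy)-4-methoxyphenyl]-5,7-dimethoxychromane-3,4-diol
Product: 15 (2R,3R)-2-[2,5-bis(benzyloxy)-4-methoxyphenyl]-3-hydroxy-5,7-dimethoxychroman-4-one
Conditions: DDQ (1.1 equiv), CH2Cl2/pH 7 phosphate buffer (10:1), 0 °C to rt
Reagents that add atoms: none
Why: Chemoselective dehydrogenation of an electron-rich benzylic alcohol by DDQ (hydride abstraction from C4, stabilised by the 5,7-dimethoxy and O1 donors); the non-benzylic C3 carbinol should not react and, unlike MnO2 on a cis-1,2-diol, DDQ does not cleave the C3–C4 bond. C2 and C3 are not touched.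

Step 11
Reactants: 15 (2R,3R)-2-[2,5-bis(benzyloxy)-4-methoxyphenyl]-3-hydroxy-5,7-dimethoxychroman-4-one
Product: 16 (2R,3R)-2-[2,5-bis(benzyloxy)-4-methoxyphenyl]-3,5,7-trimethoxychroman-4-one
Conditions: Ag2O (3 equiv), MeI (10 equiv), 4 Å MS, CH2Cl2, rt, dark
Reagents that add atoms: methyl iodide, CI
Why: Purdie methylation; Ag2O activates MeI towards the only free hydroxyl group under nearly neutral conditions, so the α-methoxy ketone should form without enolisation. Should C3 epimerise, equilibration favours the required diequatorial trans isomer.

Step 12
Reactants: 16 (2R,3R)-2-[2,5-bis(benzyloxy)-4-methoxyphenyl]-3,5,7-trimethoxychroman-4-one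
Product: 17 (2R,3R)-2-(2,5-dihydroxy-4-methoxyphenyl)-3,5,7-trimethoxychroman-4-one (CNP0281794.1)
Conditions: H2 (1 atm), 10% Pd/C, EtOAc, rt; filtration and concentration under argon
Reagents that add atoms: none
Why: Hydrogenolysis of the two aryl benzyl ethers over Pd/C under neutral conditions; the aryl ketone and the cyclic C2–O1 ether of flavanones are known to survive these conditions. The hydroquinone is released only here, with air excluded.

## Compound list

1 | 2-hydroxy-4,6-dimethoxybenzaldehyde | COc1cc(O)c(C=O)c(OC)c1 | starting material
2 | 2-ethenyl-3,5-dimethoxyphenol | C=Cc1c(O)cc(OC)cc1OC | intermediate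
3 | 2-methoxyhydroquinone (2-methoxybenzene-1,4-diol) | COc1cc(O)ccc1O | starting material
4 | 1,4-bis(benzyloxy)-2-methoxybenzene | COc1cc(OCc2ccccc2)ccc1OCc1ccccc1 | intermediate
5 | N-{[2,5-bis(benzyloxy)-4-methoxyphenyl]methylidene}-N-methylmethanaminium chloride (not isolated) | C[N+](C)=Cc1cc(OCc2ccccc2)c(OC)cc1OCc1ccccc1.[Cl-] | intermediate
6 | 2,5-bis(benzyloxy)-4-methoxybenzaldehyde | O=Cc1cc(OCc2ccccc2)c(OC)cc1OCc1ccccc1 | intermediate
7 | triethyl phosphonoacetate | CCOC(=O)CP(=O)(OCC)OCC | starting material
8 | ethyl (E)-3-[2,5-bis(benzyloxy)-4-methoxyphenyl]prop-2-enoate | CCOC(=O)/C=C/c1cc(OCc2ccccc2)c(OC)cc1OCc1ccccc1 | intermediate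
9 | (E)-3-[2,5-bis(benzyloxy)-4-methoxyphenyl]prop-2-en-1-ol | OC/C=C/c1cc(OCc2ccccc2)c(OC)cc1OCc1ccccc1 | intermediate
10 | (E)-3-[2,5-bis(benzyloxy)-4-methoxyphenyl]prop-2-en-1-yl methyl carbonate | COC(=O)OC/C=C/c1cc(OCc2ccccc2)c(OC)cc1OCc1ccccc1 | intermediate
11 | lithium 2-ethenyl-3,5-dimethoxyphenoxide (not isolated) | [Li+].[O-]c1cc(OC)cc(OC)c1C=C | intermediate
12 | (S)-1-[2,5-bis(benzyloxy)-4-methoxyphenyl]prop-2-en-1-yl 2-ethenyl-3,5-dimethoxyphenyl ether | C=Cc1c(OC)cc(OC)cc1O[C@H](c1cc(OCc2ccccc2)c(OC)cc1OCc1ccccc1)C=C | intermediate
13 | (S)-2-[2,5-bis(benzyloxy)-4-methoxyphenyl]-5,7-dimethoxy-2H-chromene | COc1cc(OC)c2c(c1)O[C@H](c1cc(OCc3ccccc3)c(OC)cc1OCc1ccccc1)C=C2 | intermediate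
14 | (2R,3S,4S)-2-[2,5-bis(benzyloxy)-4-methoxyphenyl]-5,7-dimethoxychromane-3,4-diol | COc1cc(OC)c2c(c1)O[C@H](c1cc(OCc3ccccc3)c(OC)cc1OCc1ccccc1)[C@@H](O)[C@H]2O | intermediate
15 | (2R,3R)-2-[2,5-bis(benzyloxy)-4-methoxyphenyl]-3-hydroxy-5,7-dimethoxychroman-4-one | COc1cc(OC)c2c(c1)O[C@H](c1cc(OCc3ccccc3)c(OC)cc1OCc1ccccc1)[C@@H](O)C2=O | intermediate
16 | (2R,3R)-2-[2,5-bis(benzyloxy)-4-methoxyphenyl]-3,5,7-trimethoxychroman-4-one | COc1cc(OC)c2c(c1)O[C@H](c1cc(OCc3ccccc3)c(OC)cc1OCc1ccccc1)[C@@H](OC)C2=O | intermediate
17 | (2R,3R)-2-(2,5-dihydroxy-4-methoxyphenyl)-3,5,7-trimethoxychroman-4-one | COc1cc(OC)c2c(c1)O[C@H](c1cc(O)c(OC)cc1O)[C@@H](OC)C2=O | target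

## Step count and risks

Total: 12 steps. Longest linear sequence: 11 steps (3 to 17 through steps 2–12); the ring A branch adds step 1 before the fragments meet in step 7.

**Step 8 (key step).** The most likely failure is migration of the allylic double bond by ruthenium hydrides formed from the short-lived methylidene, made worse if the flanked styrene engages slowly. This would drain material into enol ether and ring-contracted products.

Fallback: the styrene terminus is capped with a methyl group so that the catalyst can only load on the allyl ether and is released as the more robust ethylidene. The fallback sets out from 1. Wittig reaction with ethylidenetriphenylphosphorane (EtPPh3Br, KOtBu, THF) would give 3,5-dimethoxy-2-(prop-1-enyl)phenol F1 as an E/Z mixture, both isomers being usable. Its lithium salt, lithium 3,5-dimethoxy-2-(prop-1-enyl)phenoxide F2 (n-BuLi, THF, not isolated), would be etherified with 10 under the conditions of step 7 to (S)-1-[2,5-bis(benzyloxy)-4-methoxyphenyl]prop-2-en-1-yl 3,5-dimethoxy-2-(prop-1-enyl)phenyl ether F3. Ring closure with RuCl2(=CH-2-i-PrOC6H4)(H2IMes) (second-generation Hoveyda–Grubbs catalyst) in CH2Cl2 would then expel propene in place of ethylene and come back to the route at 13.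

**Step 7.** The ortho-benzyloxy group on the cinnamyl unit may lower the branched selectivity and the enantioselectivity, and reversible ionisation of the very electron-rich allylic ether at iridium may erode the enantiopurity of 12. A first adjustment within the method would be the ligand variant carrying 1-(2-methoxyphenyl)ethyl groups.

Fallback: the ether is made from the alcohol side, so that the C–O bond of the stereocentre is never broken. The fallback sets out from 6. Vinylmagnesium bromide (THF, −78 °C) would give racemic 1-[2,5-bis(benzyloxy)-4-methoxyphenyl]prop-2-en-1-ol F4. Kinetic resolution with vinyl acetate over immobilised Candida antarctica lipase B should leave (S)-1-[2,5-bis(benzyloxy)-4-methoxyphenyl]prop-2-en-1-ol F5 unreacted, the lipase by its usual preference acylating the other enantiomer to (R)-1-[2,5-bis(benzyloxy)-4-methoxyphenyl]prop-2-en-1-yl acetate F6, which is separated. F5 would be arylated with commercial 2-fluoro-4,6-dimethoxybenzaldehyde by nucleophilic aromatic substitution ortho to the formyl group (KOtBu, THF/DMF, 0 °C to rt), with retention, to (S)-2-{1-[2,5-bis(benzyloxy)-4-methoxyphenyl]prop-2-en-1-yloxy}-4,6-dimethoxybenzaldehyde F7. Wittig methylenation as in step 1 comes back to the route at 12.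

**Step 10.** Competing hydride abstraction at the ring-B-activated C2–H, acid-triggered ionisation of the C4 hydroxyl with self-condensation on ring A, or further dehydrogenation to the flavonol may lower the selectivity of the oxidation.

Fallback: the order of methylation and oxidation is reversed so that no diol is ever oxidised. The fallback sets out from 14. Bu2SnO (toluene, reflux, −H2O) would give the 3,4-O-dibutylstannylene acetal of 14 F8 (not isolated). MeI and CsF in DMF should then alkylate the equatorial C3 oxygen in preference to the pseudo-axial benzylic C4 oxygen, as is usual for cis-diol stannylene acetals, giving (2R,3S,4S)-2-[2,5-bis(benzyloxy)-4-methoxyphenyl]-3,5,7-trimethoxychroman-4-ol F9. With the diol gone, activated MnO2 (CH2Cl2, rt) can oxidise the lone benzylic alcohol, and the fallback comes back to the route at 16, passing by steps 10 and 11.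

**Step 11.** Sluggish alkylation of the hindered, hydrogen-bonded α-ketol, or enolisation on the silver oxide surface followed by ring opening or dehydrogenation to the flavonol, may limit the methylation.

Fallback: both hydroxyl groups are methylated before the ketone exists. The fallback sets out from 14. NaH and MeI (THF/DMF, 0 °C) would give (2R,3S,4S)-2-[2,5-bis(benzyloxy)-4-methoxyphenyl]-3,4,5,7-tetramethoxychromane F10. DDQ in wet CH2Cl2 should then remove the C4 hydride of the activated benzylic methyl ether, the same site selectivity that step 10 relies on, and hydrolysis of the oxocarbenium ion releases methanol, coming back to the route at 16.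

## Further compounds

F1 | step 8 | 3,5-dimethoxy-2-(prop-1-enyl)phenol (E/Z mixture) | CC=Cc1c(O)cc(OC)cc1OC
F2 | step 8 | lithium 3,5-dimethoxy-2-(prop-1-enyl)phenoxide | [Li+].[O-]c1cc(OC)cc(OC)c1C=CC
F3 | step 8 | (S)-1-[2,5-bis(benzyloxy)-4-methoxyphenyl]prop-2-en-1-yl 3,5-dimethoxy-2-(prop-1-enyl)phenyl ether | CC=Cc1c(OC)cc(OC)cc1O[C@H](c1cc(OCc2ccccc2)c(OC)cc1OCc1ccccc1)C=C
F4 | step 7 | racemic 1-[2,5-bis(benzyloxy)-4-methoxyphenyl]prop-2-en-1-ol | OC(c1cc(OCc2ccccc2)c(OC)cc1OCc1ccccc1)C=C
F5 | step 7 | (S)-1-[2,5-bis(benzyloxy)-4-methoxyphenyl]prop-2-en-1-ol | O[C@H](c1cc(OCc2ccccc2)c(OC)cc1OCc1ccccc1)C=C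
F6 | step 7 | (R)-1-[2,5-bis(benzyloxy)-4-methoxyphenyl]prop-2-en-1-yl acetate | CC(=O)O[C@@H](c1cc(OCc2ccccc2)c(OC)cc1OCc1ccccc1)C=C
F7 | step 7 | (S)-2-{1-[2,5-bis(benzyloxy)-4-methoxyphenyl]prop-2-en-1-yloxy}-4,6-dimethoxybenzaldehyde | O=Cc1c(OC)cc(OC)cc1O[C@H](c1cc(OCc2ccccc2)c(OC)cc1OCc1ccccc1)C=C
F8 | step 10 | 3,4-O-dibutylstannylene acetal of 14 (cis-fused 2,2-dibutyl-1,3,2-dioxastannolane on C3 and C4) | COc1cc(OC)c2c(c1)O[C@H](c1cc(OCc3ccccc3)c(OC)cc1OCc1ccccc1)[C@H]4O[Sn](CCCC)(CCCC)O[C@@H]24
F9 | step 10 | (2R,3S,4S)-2-[2,5-bis(benzyloxy)-4-methoxyphenyl]-3,5,7-trimethoxychroman-4-ol | COc1cc(OC)c2c(c1)O[C@H](c1cc(OCc3ccccc3)c(OC)cc1OCc1ccccc1)[C@@H](OC)[C@H]2O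
F10 | step 11 | (2R,3S,4S)-2-[2,5-bis(benzyloxy)-4-methoxyphenyl]-3,4,5,7-tetramethoxychromane | COc1cc(OC)c2c(c1)O[C@H](c1cc(OCc3ccccc3)c(OC)cc1OCc1ccccc1)[C@@H](OC)[C@H]2OC
A1 | alternative 1 | (2R,3R)-3-[2,5-bis(benzyloxy)-4-methoxyphenyl]-1-(2-fluoro-4,6-dimethoxyphenyl)-3-hydroxy-2-methoxypropan-1-one | O[C@H](c1cc(OCc2ccccc2)c(OC)cc1OCc1ccccc1)[C@@H](OC)C(=O)c1c(F)cc(OC)cc1OC
A2 | alternative 1 | 2-diazo-1-(2-fluoro-4,6-dimethoxyphenyl)ethan-1-one | [N-]=[N+]=CC(=O)c1c(F)cc(OC)cc1OC
A3 | alternative 2 | (2R,3S)-2-[2,5-bis(benzyloxy)-4-methoxyphenyl]-5,7-dimethoxychroman-3-yl acetate (2,3-trans) | COc1cc(OC)c2c(c1)O[C@H](c1cc(OCc3ccccc3)c(OC)cc1OCc1ccccc1)[C@@H](OC(C)=O)C2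
A4 | alternative 2 | 2-(hydroxymethyl)-3,5-dimethoxyphenol | COc1cc(O)c(CO)c(OC)c1
A5 | alternative 2 | 3,5-dimethoxy-6-methylidenecyclohexa-2,4-dien-1-one | C=C1C(=O)C=C(OC)C=C1OC
A6 | alternative 2 | (E)-2-[2,5-bis(benzyloxy)-4-methoxyphenyl]ethenyl acetate | CC(=O)O/C=C/c1cc(OCc2ccccc2)c(OC)cc1OCc1ccccc1
A7 | alternative 3 | (2R,3R)-2-[2,5-bis(benzyloxy)-4-methoxyphenyl]-3,5,7-trimethoxychroman-4-one (identical with 16) | COc1cc(OC)c2c(c1)O[C@H](c1cc(OCc3ccccc3)c(OC)cc1OCc1ccccc1)[C@@H](OC)C2=O
A8 | alternative 3 | 3,5-dimethoxy-2-(trimethylsilyl)phenyl trifluoromethanesulfonate | COc1cc(OC)c([Si](C)(C)C)c(OS(=O)(=O)C(F)(F)F)c1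
A9 | alternative 3 | 1,2-didehydro-3,5-dimethoxybenzene | COC1=CC(OC)=CC#C1
A10 | alternative 3 | methyl (2R,3R)-3-[2,5-bis(benzyloxy)-4-methoxyphenyl]-3-hydroxy-2-methoxypropanoate | O[C@H](c1cc(OCc2ccccc2)c(OC)cc1OCc1ccccc1)[C@@H](OC)C(=O)OC
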